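The route rests on disconnecting the C5–C10 bond of ring A. H-5 and the C10 methyl are cis and flank the C4 gem-dimethyl carbon, so with a C1=C2 double bond this pair is the retron of a γ,δ-unsaturated acid. One Ireland–Claisen ring contraction of an alkenyl δ-lactone therefore closes ring A, forms the C5–C10 bond and sets both centres, the lactone carbinol carbon (C2) passing its configuration on through a ring-enforced boat. The precursor is an (R)-6-alkenyl-4,4-dimethyloxan-2-one whose (E)-trisubstituted alkene carries the C10 methyl and a ketal-masked 2-oxopropyl arm (C9, C8, C7); ring B and the side chain follow by aldol, alkylation and carbonyl additions from the convex face.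

Key step: step 8

Remark: labdane numbering is used; as drawn, the target is a 5,10-cis-fused decalin with H-5, the C10 methyl, the C9 side chain, the C8 methyl and the C6 acetoxy group on one face of ring B (β) and ring A and the C8 hydroxyl on the other (α), and the (6R,E)-lactone 14 maps onto 5S,10R through the boat.

Step 1
Reactants: 1 pent-4-yn-2-ol; 2 trimethylaluminium
Product: 4 (E)-5-iodo-4-methylpent-4-en-2-ol (racemic), via alkenylalane 3 (not isolated)
Conditions: Me3Al (3 equiv), Cp2ZrCl2 (0.25 equiv), CH2Cl2, 0 °C to rt; then I2, THF, −30 to 0 °C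
Reagents that add atoms: trimethylaluminium (C[Al](C)C); iodine (II)
Why: Negishi zirconium-catalysed carboalumination adds methyl and aluminium syn across the terminal alkyne with aluminium at the terminus, and iodinolysis with retention gives the (E)-iodoalkene that later fixes the C1=C10 geometry, the hydroxyl being carried as its aluminium alkoxide and its racemic centre being removed in step 2.

Step 2
Reactants: 4 (E)-5-iodo-4-methylpent-4-en-2-ol
Product: 5 (E)-5-iodo-4-methylpent-4-en-2-one
Conditions: Dess–Martin periodinane, NaHCO3, CH2Cl2, 0 °C to rt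
Reagents that add atoms: none
Why: Dess–Martin oxidation of the secondary alcohol under buffered, non-basic conditions should leave the β,γ-double bond in place and its geometry untouched.

Step 3
Reactants: 5 (E)-5-iodo-4-methylpent-4-en-2-one
Product: 6 2-[(2E)-3-iodo-2-methylprop-2-en-1-yl]-2-methyl-1,3-dioxolane
Conditions: Me3SiOCH2CH2OSiMe3, Me3SiOTf (5 mol %), CH2Cl2, −78 °C; pyridine quench
Reagents that add atoms: 1,2-bis(trimethylsilyloxy)ethane (C[Si](C)(C)OCCO[Si](C)(C)C)
Why: Noyori ketalisation runs under aprotic conditions at low temperature, so the skipped enone is masked without migration of the double bond into conjugation.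

Step 4
Reactants: 7 3,3-dimethylglutaric anhydride
Product: 8 5-methoxy-3,3-dimethyl-5-oxopentanoic acid
Conditions: MeOH, reflux
Reagents that add atoms: methanol (CO)
Why: Alcoholysis of the symmetrical cyclic anhydride can give only one half-ester.

Step 5
Reactants: 8 5-methoxy-3,3-dimethyl-5-oxopentanoic acid
Product: 9 methyl 5-chloro-3,3-dimethyl-5-oxopentanoate
Conditions: (COCl)2, DMF (cat.), CH2Cl2, 0 °C to rt
Reagents that add atoms: oxalyl chloride (O=C(Cl)C(=O)Cl)
Why: Vilsmeier-catalysed acid chloride formation is standard and leaves the methyl ester alone.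

Step 6
Reactants: 6 2-[(2E)-3-iodo-2-methylprop-2-en-1-yl]-2-methyl-1,3-dioxolane; 9 methyl 5-chloro-3,3-dimethyl-5-oxopentanoate
Product: 12 methyl (6E)-3,3,7-trimethyl-8-(2-methyl-1,3-dioxolan-2-yl)-5-oxooct-6-enoate, via alkenyllithium 10 (not isolated), via alkenylzinc chloride 11 (not isolated)
Conditions: t-BuLi (2.0 equiv), Et2O, −78 °C; ZnCl2, THF, −78 to 0 °C; then 9, Pd(PPh3)4 (5 mol %), THF, 0 °C to rt
Reagents that add atoms: none
Why: Iodine–lithium exchange and transmetalation to zinc keep the alkene geometry, and the Negishi acylation (coupling of an alkenylzinc with an acid chloride on zerovalent palladium) stops at the ketone and spares ester and ketal.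

Step 7
Reactants: 12 methyl (6E)-3,3,7-trimethyl-8-(2-methyl-1,3-dioxolan-2-yl)-5-oxooct-6-enoate
Product: 14 (6R)-4,4-dimethyl-6-[(1E)-2-methyl-3-(2-methyl-1,3-dioxolan-2-yl)prop-1-en-1-yl]oxan-2-one, via hydroxy ester 13 (not isolated)
Conditions: (S)-Me-CBS [(3aS)-1-methyl-3,3-diphenyltetrahydro-1H,3H-pyrrolo[1,2-c][1,3,2]oxazaborole] (0.2 equiv), catecholborane (1.5 equiv), toluene, −78 °C; aqueous work-up; then pyridinium p-toluenesulfonate (0.1 equiv), toluene, 60 °C
Reagents that add atoms: none
Why: Corey–Bakshi–Shibata reduction with the (S)-oxazaborolidine should deliver hydride to the carbonyl only (1,2-reduction) with the alkenyl group as the large substituent, setting the (R)-carbinol centre C2, and the δ-hydroxy ester then lactonises by mild acid-catalysed transesterification helped by the gem-dimethyl (Thorpe–Ingold) effect.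

Step 8
Reactants: 14 (6R)-4,4-dimethyl-6-[(1E)-2-methyl-3-(2-methyl-1,3-dioxolan-2-yl)prop-1-en-1-yl]oxan-2-one
Product: 17 (1S,2R)-2,6,6-trimethyl-2-[(2-methyl-1,3-dioxolan-2-yl)methyl]cyclohex-3-ene-1-carboxylic acid, via silyl ketene acetal 15 (not isolated), via trimethylsilyl ester 16 (not isolated)
Conditions: Me3SiCl, Et3N, THF, −78 °C, then LiN(iPr)2 (1.2 equiv), −78 °C to rt; toluene, 110 °C (sealed); then H2O, THF, pH 5 buffer
Reagents that add atoms: none
Why: In situ silylation of the kinetically formed lactone enolate gives cyclic ketene acetal 15, which on heating undergoes a concerted suprafacial [3,3]-sigmatropic shift in which C5–C10 forms while the allylic C2–O bond breaks, so the lactone opens to silyl ester 16 as the carbocycle closes. The closest known reaction is the Ireland–Claisen rearrangement in its lactone ring-contraction form, known to turn 6-alkenyl oxan-2-ones into cyclohex-3-ene-1-carboxylic acids. Ring A closes pericyclically, not by an ionic exo or endo attack: C5 bonds to the distal alkene carbon C10 within a boat-shaped six-atom array (C5, C6, O, C2, C1, C10) that the C3–C4 tether enforces as in a bicyclo[2.2.2]octane. C5 is controlled by the C2 carbinol centre, since the alkenyl arm can reach only the ketene acetal face on which it stands, and C10 is controlled by the E geometry of C1=C10 inside that boat, which puts the C9 arm cis to the carboxyl carbon C6 and the C10 methyl cis to H-5. The step needs complete chirality transfer and a [3,3] shift that outruns ionisation of the allylic C2–O bond, C-silylation and desilylation; internal quenching with Me3SiCl, the Et3N buffer and the absence of any chair alternative in the six-membered lactone should secure this, while the compression between the C10 methyl and the C4 methyls is met with temperature only.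

Step 9
Reactants: 17 (1S,2R)-2,6,6-trimethyl-2-[(2-methyl-1,3-dioxolan-2-yl)methyl]cyclohex-3-ene-1-carboxylic acid
Product: 18 (1S,2S)-2,6,6-trimethyl-2-[(2-methyl-1,3-dioxolan-2-yl)methyl]cyclohexane-1-carboxylic acid
Conditions: H2 (1 atm), Pd on carbon (10%), EtOAc, rt
Reagents that add atoms: none
Why: Heterogeneous catalytic hydrogenation saturates C1=C2 while it is the only alkene in the molecule, makes no stereocentre and spares acid and ketal (the C2 descriptor changes only through the CIP ranking).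

Step 10
Reactants: 18 (1S,2S)-2,6,6-trimethyl-2-[(2-methyl-1,3-dioxolan-2-yl)methyl]cyclohexane-1-carboxylic acid
Product: 19 [(1S,2S)-2,6,6-trimethyl-2-[(2-methyl-1,3-dioxolan-2-yl)methyl]cyclohexyl]methanol
Conditions: LiAlH4, THF, 0 °C to reflux; H2O, 15% aq. NaOH work-up
Reagents that add atoms: none
Why: Lithium aluminium hydride reduction of the hindered acid gives the primary alcohol at C6 under basic conditions that spare the dioxolane and cannot epimerise C5.

Step 11
Reactants: 19 [(1S,2S)-2,6,6-trimethyl-2-[(2-methyl-1,3-dioxolan-2-yl)methyl]cyclohexyl]methanol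
Product: 20 (1S,2S)-2,6,6-trimethyl-2-[(2-methyl-1,3-dioxolan-2-yl)methyl]cyclohexane-1-carbaldehyde
Conditions: Dess–Martin periodinane, NaHCO3, CH2Cl2, 0 °C to rt
Reagents that add atoms: none
Why: Dess–Martin oxidation stops at the aldehyde and is neutral, so the α-centre C5, shielded by two quaternary neighbours, should not epimerise.

Step 12
Reactants: 20 (1S,2S)-2,6,6-trimethyl-2-[(2-methyl-1,3-dioxolan-2-yl)methyl]cyclohexane-1-carbaldehyde
Product: 22 (4aS,8aS)-5,5,8a-trimethyl-4a,5,6,7,8,8a-hexahydronaphthalen-2(1H)-one, via keto aldehyde 21 (not isolated)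
Conditions: 1 M HCl, THF, rt; then KOH (0.1 M), MeOH, 0 °C to rt
Reagents that add atoms: water (O)
Why: Acid hydrolysis frees the methyl ketone and a base-mediated intramolecular aldol condensation (Robinson-type cyclodehydration) closes ring B through its only six-membered option, the C7 methyl enolate attacking the C6 aldehyde, while the hindered tertiary C5–H is left alone under these mild conditions so that the cis ring fusion is kept.

Step 13
Reactants: 23 2-(2-bromoethyl)-2-methyl-1,3-dioxolane
Product: 24 2-(2-iodoethyl)-2-methyl-1,3-dioxolane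
Conditions: NaI, NaHCO3, acetone, reflux
Reagents that add atoms: sodium iodide ([Na+].[I-])
Why: Finkelstein halide exchange, driven by precipitation of NaBr, gives the more reactive primary iodide.

Step 14
Reactants: 22 (4aS,8aS)-5,5,8a-trimethyl-4a,5,6,7,8,8a-hexahydronaphthalen-2(1H)-one; 24 2-(2-iodoethyl)-2-methyl-1,3-dioxolane
Product: 26 (1S,4aS,8aR)-5,5,8a-trimethyl-1-[2-(2-methyl-1,3-dioxolan-2-yl)ethyl]-4a,5,6,7,8,8a-hexahydronaphthalen-2(1H)-one, via lithium dienolate 25 (not isolated)
Conditions: LiN(iPr)2 (1.05 equiv), THF, −78 °C; then 24, DMPU, −78 to −20 °C; cold aq. NH4Cl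
Reagents that add atoms: none
Why: Kinetic α′-deprotonation of the enone gives the cross-conjugated lithium dienolate (the γ-hydrogen on C5 is tertiary and shielded), and SN2 alkylation at C9 should occur axially on the face opposite the axial C1–C10 bond of the cis-fused ring A, that is cis to the C10 methyl, the cold quench preventing equilibration of the axial side chain.

Step 15
Reactants: 26 (1S,4aS,8aR)-5,5,8a-trimethyl-1-[2-(2-methyl-1,3-dioxolan-2-yl)ethyl]-4a,5,6,7,8,8a-hexahydronaphthalen-2(1H)-one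
Product: 28 (1S,4S,4aS,8aR)-4-hydroxy-5,5,8a-trimethyl-1-[2-(2-methyl-1,3-dioxolan-2-yl)ethyl]octahydronaphthalen-2(1H)-one, via pinacol boronate 27 (not isolated)
Conditions: B2pin2 (1.1 equiv), CuCl (5 mol %), Xantphos (5 mol %), NaOtBu (10 mol %), MeOH (2 equiv), THF, rt; then NaBO3·4H2O, THF/H2O, rt
Reagents that add atoms: sodium perborate ([Na+].[O-]OB=O)
Why: Copper-catalysed conjugate borylation of the enone followed by stereoretentive boron-to-oxygen oxidation amounts to a conjugate hydration, and the bulky copper–boryl species should attack C6 trans to both ring-A carbons (C4 on C5 and the axial C1 on C10), giving the equatorial 6β-hydroxyl on the face of H-5.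

Step 16
Reactants: 28 (1S,4S,4aS,8aR)-4-hydroxy-5,5,8a-trimethyl-1-[2-(2-methyl-1,3-dioxolan-2-yl)ethyl]octahydronaphthalen-2(1H)-one
Product: 30 4-[(1S,2S,4S,4aS,8aR)-2,4-dihydroxy-2,5,5,8a-tetramethyldecahydronaphthalen-1-yl]butan-2-one, via ketal diol 29 (not isolated)
Conditions: CeCl3 (4 equiv), MeLi (4 equiv), THF, −78 °C; then 1 M HCl, THF, rt
Reagents that add atoms: methyllithium (C[Li]); water (O)
Why: The organocerium reagent MeCeCl2 adds to the enolisable β-hydroxy ketone without enolisation or retro-aldol cleavage, and with ring B as a chair whose α-face is blocked by the syn-axial C1 of ring A it should enter equatorially from the β-face to give the equatorial C8 methyl and the axial 8α-hydroxyl, after which dilute aqueous acid frees the side-chain ketone.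

Step 17
Reactants: 30 4-[(1S,2S,4S,4aS,8aR)-2,4-dihydroxy-2,5,5,8a-tetramethyldecahydronaphthalen-1-yl]butan-2-one
Product: 31 ethyl (2E)-5-[(1S,2S,4S,4aS,8aR)-2,4-dihydroxy-2,5,5,8a-tetramethyldecahydronaphthalen-1-yl]-3-methylpent-2-enoate
Conditions: (EtO)2P(O)CH2CO2Et (3 equiv), NaH (3 equiv), THF, 0 to 50 °C
Reagents that add atoms: triethyl phosphonoacetate (CCOC(=O)CP(=O)(OCC)OCC)
Why: Horner–Wadsworth–Emmons olefination of the methyl ketone under equilibrating conditions should favour the (E)-enoate with the ester trans to the larger CH2 chain, the stabilised carbanion is too weak a base to disturb the free diol, and any minor (Z)-isomer is removed by chromatography.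

Step 18
Reactants: 31 ethyl (2E)-5-[(1S,2S,4S,4aS,8aR)-2,4-dihydroxy-2,5,5,8a-tetramethyldecahydronaphthalen-1-yl]-3-methylpent-2-enoate
Product: 32 (2E)-5-[(1S,2S,4S,4aS,8aR)-2,4-dihydroxy-2,5,5,8a-tetramethyldecahydronaphthalen-1-yl]-3-methylpent-2-enoic acid
Conditions: LiOH, THF/MeOH/H2O, 40 °C; then 1 M HCl to pH 3, 0 °C
Reagents that add atoms: lithium hydroxide ([Li+].[OH-])
Why: Saponification is placed before the acetate is introduced, so no choice between two esters is needed and the alkene geometry is not affected.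

Step 19
Reactants: 32 (2E)-5-[(1S,2S,4S,4aS,8aR)-2,4-dihydroxy-2,5,5,8a-tetramethyldecahydronaphthalen-1-yl]-3-methylpent-2-enoic acid
Product: 34 (2E)-5-[(1S,2S,4S,4aS,8aR)-4-acetoxy-2-hydroxy-2,5,5,8a-tetramethyldecahydronaphthalen-1-yl]-3-methylpent-2-enoic acid, via mixed anhydride 33 (not isolated)
Conditions: Ac2O, pyridine, 4-(dimethylamino)pyridine (cat.), CH2Cl2, 0 °C to rt; then H2O, NaHCO3, THF, rt
Reagents that add atoms: acetic anhydride (CC(=O)OC(C)=O)
Why: Nucleophile-catalysed acylation esterifies only the secondary equatorial C6 hydroxyl (the tertiary axial C8 hydroxyl is inert), and the acetic mixed anhydride formed at C15 is hydrolysed back to the acid in the aqueous stage.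

Compound list

1 | pent-4-yn-2-ol | CC(O)CC#C | starting material
2 | trimethylaluminium | C[Al](C)C | starting material
3 | [(1E)-4-(dimethylalumanyloxy)-2-methylpent-1-en-1-yl]dimethylalumane (alkenylalane) | C[Al](C)/C=C(\C)CC(C)O[Al](C)C | intermediate
4 | (E)-5-iodo-4-methylpent-4-en-2-ol (racemic) | CC(O)C/C(C)=C/I | intermediate
5 | (E)-5-iodo-4-methylpent-4-en-2-one | CC(=O)C/C(C)=C/I | intermediate
6 | 2-[(2E)-3-iodo-2-methylprop-2-en-1-yl]-2-methyl-1,3-dioxolane | CC1(C/C(C)=C/I)OCCO1 | intermediate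
7 | 3,3-dimethylglutaric anhydride | O=C1CC(C)(C)CC(=O)O1 | starting material
8 | 5-methoxy-3,3-dimethyl-5-oxopentanoic acid | COC(=O)CC(C)(C)CC(=O)O | intermediate
9 | methyl 5-chloro-3,3-dimethyl-5-oxopentanoate | COC(=O)CC(C)(C)CC(=O)Cl | intermediate
10 | [(1E)-2-methyl-3-(2-methyl-1,3-dioxolan-2-yl)prop-1-en-1-yl]lithium (alkenyllithium) | [Li]/C=C(\C)CC1(C)OCCO1 | intermediate
11 | chloro[(1E)-2-methyl-3-(2-methyl-1,3-dioxolan-2-yl)prop-1-en-1-yl]zinc (alkenylzinc chloride) | Cl[Zn]/C=C(\C)CC1(C)OCCO1 | intermediate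
12 | methyl (6E)-3,3,7-trimethyl-8-(2-methyl-1,3-dioxolan-2-yl)-5-oxooct-6-enoate | COC(=O)CC(C)(C)CC(=O)/C=C(\C)CC1(C)OCCO1 | intermediate
13 | methyl (5R,6E)-5-hydroxy-3,3,7-trimethyl-8-(2-methyl-1,3-dioxolan-2-yl)oct-6-enoate (hydroxy ester) | COC(=O)CC(C)(C)C[C@@H](O)/C=C(\C)CC1(C)OCCO1 | intermediate
14 | (6R)-4,4-dimethyl-6-[(1E)-2-methyl-3-(2-methyl-1,3-dioxolan-2-yl)prop-1-en-1-yl]oxan-2-one (key-step precursor) | O=C1CC(C)(C)C[C@H](/C=C(\C)CC2(C)OCCO2)O1 | intermediate
15 | trimethyl{[(2R)-4,4-dimethyl-2-[(1E)-2-methyl-3-(2-methyl-1,3-dioxolan-2-yl)prop-1-en-1-yl]-3,4-dihydro-2H-pyran-6-yl]oxy}silane (silyl ketene acetal) | C[Si](C)(C)OC1=CC(C)(C)C[C@H](/C=C(\C)CC2(C)OCCO2)O1 | intermediate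
16 | trimethylsilyl (1S,2R)-2,6,6-trimethyl-2-[(2-methyl-1,3-dioxolan-2-yl)methyl]cyclohex-3-ene-1-carboxylate | C[Si](C)(C)OC(=O)[C@H]1C(C)(C)CC=C[C@@]1(C)CC2(C)OCCO2 | intermediate
17 | (1S,2R)-2,6,6-trimethyl-2-[(2-methyl-1,3-dioxolan-2-yl)methyl]cyclohex-3-ene-1-carboxylic acid (key-step product) | OC(=O)[C@H]1C(C)(C)CC=C[C@@]1(C)CC2(C)OCCO2 | intermediate
18 | (1S,2S)-2,6,6-trimethyl-2-[(2-methyl-1,3-dioxolan-2-yl)methyl]cyclohexane-1-carboxylic acid | OC(=O)[C@H]1C(C)(C)CCC[C@@]1(C)CC2(C)OCCO2 | intermediate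
19 | [(1S,2S)-2,6,6-trimethyl-2-[(2-methyl-1,3-dioxolan-2-yl)methyl]cyclohexyl]methanol | OC[C@H]1C(C)(C)CCC[C@@]1(C)CC2(C)OCCO2 | intermediate
20 | (1S,2S)-2,6,6-trimethyl-2-[(2-methyl-1,3-dioxolan-2-yl)methyl]cyclohexane-1-carbaldehyde | O=C[C@H]1C(C)(C)CCC[C@@]1(C)CC2(C)OCCO2 | intermediate
21 | (1S,2S)-2,6,6-trimethyl-2-(2-oxopropyl)cyclohexane-1-carbaldehyde (keto aldehyde) | O=C[C@H]1C(C)(C)CCC[C@@]1(C)CC(C)=O | intermediate
22 | (4aS,8aS)-5,5,8a-trimethyl-4a,5,6,7,8,8a-hexahydronaphthalen-2(1H)-one (cis-fused ring-B enone, C8=O, C6=C7) | O=C1C=C[C@H]2C(C)(C)CCC[C@@]2(C)C1 | intermediate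
23 | 2-(2-bromoethyl)-2-methyl-1,3-dioxolane | CC1(CCBr)OCCO1 | starting material
24 | 2-(2-iodoethyl)-2-methyl-1,3-dioxolane | CC1(CCI)OCCO1 | intermediate
25 | lithium (4aS,8aR)-5,5,8a-trimethyl-4a,5,6,7,8,8a-hexahydronaphthalen-2-olate (cross-conjugated dienolate, C8=C9 and C6=C7) | [Li]OC1=C[C@]2(C)CCCC(C)(C)[C@@H]2C=C1 | intermediate
26 | (1S,4aS,8aR)-5,5,8a-trimethyl-1-[2-(2-methyl-1,3-dioxolan-2-yl)ethyl]-4a,5,6,7,8,8a-hexahydronaphthalen-2(1H)-one | O=C1C=C[C@H]2C(C)(C)CCC[C@@]2(C)[C@@H]1CCC3(C)OCCO3 | intermediate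
27 | (1S,4S,4aS,8aR)-5,5,8a-trimethyl-1-[2-(2-methyl-1,3-dioxolan-2-yl)ethyl]-4-(4,4,5,5-tetramethyl-1,3,2-dioxaborolan-2-yl)octahydronaphthalen-2(1H)-one (pinacol boronate) | O=C1C[C@H](B2OC(C)(C)C(C)(C)O2)[C@H]3C(C)(C)CCC[C@@]3(C)[C@@H]1CCC4(C)OCCO4 | intermediate
28 | (1S,4S,4aS,8aR)-4-hydroxy-5,5,8a-trimethyl-1-[2-(2-methyl-1,3-dioxolan-2-yl)ethyl]octahydronaphthalen-2(1H)-one | O=C1C[C@H](O)[C@H]2C(C)(C)CCC[C@@]2(C)[C@@H]1CCC3(C)OCCO3 | intermediate
29 | (1S,2S,4S,4aS,8aR)-2,5,5,8a-tetramethyl-1-[2-(2-methyl-1,3-dioxolan-2-yl)ethyl]decahydronaphthalene-2,4-diol (ketal diol) | O[C@H]1C[C@](C)(O)[C@@H](CCC2(C)OCCO2)[C@]3(C)CCCC(C)(C)[C@H]13 | intermediate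
30 | 4-[(1S,2S,4S,4aS,8aR)-2,4-dihydroxy-2,5,5,8a-tetramethyldecahydronaphthalen-1-yl]butan-2-one | O[C@H]1C[C@](C)(O)[C@@H](CCC(C)=O)[C@]2(C)CCCC(C)(C)[C@H]12 | intermediate
31 | ethyl (2E)-5-[(1S,2S,4S,4aS,8aR)-2,4-dihydroxy-2,5,5,8a-tetramethyldecahydronaphthalen-1-yl]-3-methylpent-2-enoate | O[C@H]1C[C@](C)(O)[C@@H](CC/C(C)=C/C(=O)OCC)[C@]2(C)CCCC(C)(C)[C@H]12 | intermediate
32 | (2E)-5-[(1S,2S,4S,4aS,8aR)-2,4-dihydroxy-2,5,5,8a-tetramethyldecahydronaphthalen-1-yl]-3-methylpent-2-enoic acid | O[C@H]1C[C@](C)(O)[C@@H](CC/C(C)=C/C(=O)O)[C@]2(C)CCCC(C)(C)[C@H]12 | intermediate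
33 | acetic (2E)-5-[(1S,2S,4S,4aS,8aR)-4-acetoxy-2-hydroxy-2,5,5,8a-tetramethyldecahydronaphthalen-1-yl]-3-methylpent-2-enoic anhydride (mixed anhydride) | CC(=O)O[C@H]1C[C@](C)(O)[C@@H](CC/C(C)=C/C(=O)OC(C)=O)[C@]2(C)CCCC(C)(C)[C@H]12 | intermediate
34 | (2E)-5-[(1S,2S,4S,4aS,8aR)-4-acetoxy-2-hydroxy-2,5,5,8a-tetramethyldecahydronaphthalen-1-yl]-3-methylpent-2-enoic acid | CC(=O)O[C@H]1C[C@](C)(O)[C@@H](CC/C(C)=C/C(=O)O)[C@]2(C)CCCC(C)(C)[C@H]12 | target

Total step count: 19. Longest linear sequence: 16 steps (steps 1–3, 6–12, 14–19).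

Steps most likely to fail

Step 8. The rearrangement may stall under the compression between the C10 methyl and the C4 methyls, or be outrun by ionisation of the allylic C2–O bond and elimination. The fallback makes the same C5–C10 bond by an acyclic, chair-type Ireland–Claisen rearrangement and closes ring A afterwards by metathesis; it sets out from iodide 6 and half-ester 8 and returns at acid 17. Lithiation of 6 (t-BuLi) and acylation with N-methoxy-N-methylacetamide gives methyl enone F1, which the (R)-Me-CBS catalyst with catecholborane reduces to (S)-allylic alcohol F2. Half-ester 8 is reduced at the acid with BH3·SMe2 to hydroxy ester F3, oxidised with Dess–Martin periodinane to aldehyde ester F4, methylenated with Ph3P=CH2 to alkenyl ester F5 and saponified with LiOH to alkenoic acid F6. Steglich esterification of F2 with F6 (dicyclohexylcarbodiimide, 4-(dimethylamino)pyridine) gives allylic ester F7. Enolisation with LiN(iPr)2 in THF/DMPU places the alkyl group cis to the metal-bound oxygen; silylation with t-BuMe2SiCl and warming should then give, through a chair with the carbinol methyl equatorial, Claisen acid F8 with C5 and C10 as in 17. Ring-closing metathesis with the second-generation Grubbs catalyst RuCl2(=CHPh)(H2IMes)(PCy3) closes ring A with loss of propene and gives 17.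

Step 14. SN2 displacement of an unactivated primary iodide at a neopentyl-type dienolate carbon may be slow, so that proton transfer and equilibration of the axial side chain compete. The fallback brings the four-carbon unit in by conjugate addition; it sets out from enone 22 and returns at 26. Trapping the kinetic dienolate (LiN(iPr)2, Me3SiCl) gives silyl dienol ether F9, and a Mukaiyama–Michael addition to methyl vinyl ketone (TiCl4, Ti(OiPr)4, CH2Cl2, −78 °C), with the same axial approach to C9, gives diketone F10. The saturated methyl ketone is then ketalised selectively (Me3SiOCH2CH2OSiMe3, Me3SiOTf cat., −78 °C), the hindered conjugated ring ketone reacting far more slowly, to give 26.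

Step 16. Facial selectivity at C8 may be poor, because the equatorial path passes the axial C9 side chain while the axial path passes C1. The fallback installs the two C8 substituents under thermodynamic control of the carbon–carbon bond; it sets out from hydroxy ketone 28 and returns at keto diol 30. Silylation (Et3SiCl, imidazole) gives silyl ether F11. Dimethylsulfoxonium methylide (Me3S(O)I, NaH, DMSO; Corey–Chaykovsky reaction, in which reversible betaine formation places the new C–C bond equatorial and the oxygen axial) gives spiro-epoxide F12. LiEt3BH opens the epoxide at its methylene carbon to tertiary alcohol F13, and 1 M HCl in THF removes the silyl ether and the ketal to give 30.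

Further compounds

F1 | step 8 | (3E)-4-methyl-5-(2-methyl-1,3-dioxolan-2-yl)pent-3-en-2-one | CC(=O)/C=C(\C)CC1(C)OCCO1
F2 | step 8 | (2S,3E)-4-methyl-5-(2-methyl-1,3-dioxolan-2-yl)pent-3-en-2-ol | C[C@H](O)/C=C(\C)CC1(C)OCCO1
F3 | step 8 | methyl 5-hydroxy-3,3-dimethylpentanoate | COC(=O)CC(C)(C)CCO
F4 | step 8 | methyl 3,3-dimethyl-5-oxopentanoate | COC(=O)CC(C)(C)CC=O
F5 | step 8 | methyl 3,3-dimethylhex-5-enoate | COC(=O)CC(C)(C)CC=C
F6 | step 8 | 3,3-dimethylhex-5-enoic acid | OC(=O)CC(C)(C)CC=C
F7 | step 8 | (2S,3E)-4-methyl-5-(2-methyl-1,3-dioxolan-2-yl)pent-3-en-2-yl 3,3-dimethylhex-5-enoate | C=CCC(C)(C)CC(=O)O[C@@H](C)/C=C(\C)CC1(C)OCCO1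
F8 | step 8 | (2S,3R,4E)-3-methyl-3-[(2-methyl-1,3-dioxolan-2-yl)methyl]-2-(2-methylpent-4-en-2-yl)hex-4-enoic acid | OC(=O)[C@@H](C(C)(C)CC=C)[C@@](C)(/C=C/C)CC1(C)OCCO1
F9 | step 14 | trimethyl{[(4aS,8aR)-5,5,8a-trimethyl-4a,5,6,7,8,8a-hexahydronaphthalen-2-yl]oxy}silane | C[Si](C)(C)OC1=C[C@]2(C)CCCC(C)(C)[C@@H]2C=C1
F10 | step 14 | (1S,4aS,8aR)-5,5,8a-trimethyl-1-(3-oxobutyl)-4a,5,6,7,8,8a-hexahydronaphthalen-2(1H)-one | O=C1C=C[C@H]2C(C)(C)CCC[C@@]2(C)[C@@H]1CCC(C)=O
F11 | step 16 | (1S,4S,4aS,8aR)-5,5,8a-trimethyl-1-[2-(2-methyl-1,3-dioxolan-2-yl)ethyl]-4-[(triethylsilyl)oxy]octahydronaphthalen-2(1H)-one | O=C1C[C@H](O[Si](CC)(CC)CC)[C@H]2C(C)(C)CCC[C@@]2(C)[C@@H]1CCC3(C)OCCO3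
F12 | step 16 | spiro-epoxide at C8 of F11 (epoxide oxygen α and axial, methylene β), 6β-triethylsilyl ether | CC[Si](CC)(CC)O[C@H]1C[C@@]2(CO2)[C@@H](CCC3(C)OCCO3)[C@]4(C)CCCC(C)(C)[C@H]14
F13 | step 16 | (1S,2S,4S,4aS,8aR)-2,5,5,8a-tetramethyl-1-[2-(2-methyl-1,3-dioxolan-2-yl)ethyl]-4-[(triethylsilyl)oxy]decahydronaphthalen-2-ol | CC[Si](CC)(CC)O[C@H]1C[C@](C)(O)[C@@H](CCC2(C)OCCO2)[C@]3(C)CCCC(C)(C)[C@H]13
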